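**Plan**
- Retrosynthetic cuts, in order: the O–CH3 bond at C8. Then the C8–C8a bond of ring A (flavone numbering), which unfolds ring A to a 4-hydroxycyclobutenone. Then the C5–C4a bond (squarate carbonyl plus metalated pyranone). Last, the C2–C3 and O1–C8a bonds of ring C (aldehyde plus siloxydiene).
- Enabling feature: ring A carries oxygen on each of C5, C6, C7 and C8. C5–O and C8–O are para to each other, and the methoxy-bearing carbons C6 and C7 lie between them. This C4O4 unit is dimethyl squarate, and the two remaining ring A atoms, C4a and C8a, are a C=C bond of a 4-pyranone (ring C).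
- Forward order: ring B arrives with the aldehyde. Ring C is built first by a hetero-Diels–Alder reaction, iodinated at the future C4a and dehydrogenated. The squarate is then attached at C4a, and ring A closes last by four-electron opening and six-electron closure.
- The two phenols formed differ through the hydrogen bond from the C5 hydroxyl to the C4 carbonyl, so one equivalent of methylating agent finishes the route at the C8 oxygen.
- Stereochemistry: the target has no stereocentre. The centres that arise on the way (C2 of the dihydropyranones, the cyclobutenone carbinol carbon, C8a of the closure product) are racemic and all erased. Only the sense of rotation in the ring opening needs control.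

Key step: step 5

Remark: all chiral intermediates are carried as racemates, a SMILES with stereo marks shows relative configuration only, and the three starting materials are commercial.

**Step 1**
Reactants: 1 2,4,5-trimethoxybenzaldehyde; 2 trans-1-methoxy-3-(trimethylsilyloxy)buta-1,3-diene
Product: 4 rac-2-(2,4,5-trimethoxyphenyl)-2,3-dihydro-4H-pyran-4-one, via silyl enol ether cycloadduct 3 (not isolated)
Conditions: ZnCl2, THF, rt; then TFA (cat.), CH2Cl2, 0 °C; aqueous work-up
Reagents that add atoms: none
Why: The ZnCl2-promoted hetero-Diels–Alder reaction of this siloxydiene with aromatic aldehydes is a standard entry to 2-aryl-2,3-dihydro-4-pyranones, the acid treatment expels methanol and the silyl group from cycloadduct 3, and the lone stereocentre at C2 needs no control because it forms as a racemate and is erased in step 3.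

**Step 2**
Reactants: 4 rac-2-(2,4,5-trimethoxyphenyl)-2,3-dihydro-4H-pyran-4-one
Product: 5 rac-5-iodo-2-(2,4,5-trimethoxyphenyl)-2,3-dihydro-4H-pyran-4-one
Conditions: I2, pyridine/CH2Cl2, 0 °C to rt
Reagents that add atoms: iodine, II
Why: Electrophilic alpha-iodination of an enone with I2 and pyridine occurs at pyranone C5 (the future C4a), the only nucleophilic carbon of the vinylogous ester, pyridine then removes the C5 proton, and this weak, acid-free iodine source should leave the trimethoxyphenyl ring untouched.

**Step 3**
Reactants: 5 rac-5-iodo-2-(2,4,5-trimethoxyphenyl)-2,3-dihydro-4H-pyran-4-one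
Product: 6 5-iodo-2-(2,4,5-trimethoxyphenyl)-4H-pyran-4-one
Conditions: DDQ, 1,4-dioxane, 100 °C
Reagents that add atoms: none
Why: This is the DDQ dehydrogenation used for flavanone-to-flavone conversion, in which hydride leaves C2 (benzylic to a strongly donating aryl ring and alpha to the ring oxygen), the C3 proton follows, the cyclically conjugated 4-pyranone provides the driving force, and the vinyl iodide is inert to DDQ.

**Step 4**
Reactants: 6 5-iodo-2-(2,4,5-trimethoxyphenyl)-4H-pyran-4-one; 7 dimethyl squarate (3,4-dimethoxycyclobut-3-ene-1,2-dione)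
Product: 9 rac-4-hydroxy-2,3-dimethoxy-4-[4-oxo-6-(2,4,5-trimethoxyphenyl)-4H-pyran-3-yl]cyclobut-2-en-1-one, via pyranon-3-ylmagnesium chloride 8 (not isolated)
Conditions: iPrMgCl·LiCl, THF, −40 °C; cannulated into 7 (slight excess), THF, −78 to −30 °C; sat. aq NH4Cl
Reagents that add atoms: isopropylmagnesium chloride, CC(C)[Mg]Cl (supplies the MgCl of 8; no atom of it remains in 9)
Why: Iodine–magnesium exchange is fast on alkenyl iodides flanked by a carbonyl group and a beta-oxygen (as in 5-iodo-1,3-dioxin-4-ones) and at low temperature outruns beta-elimination, after which the Grignard reagent adds 1,2 to one of the two equivalent squarate carbonyls, giving a racemic carbinol carbon that is erased in step 5.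

**Step 5**
Reactants: 9 rac-4-hydroxy-2,3-dimethoxy-4-[4-oxo-6-(2,4,5-trimethoxyphenyl)-4H-pyran-3-yl]cyclobut-2-en-1-one
Product: 12 5,8-dihydroxy-6,7-dimethoxy-2-(2,4,5-trimethoxyphenyl)-4H-chromen-4-one, via dienylketene 10 (not isolated), via 8aH-chromene-4,8-dione tautomer 11 (not isolated)
Conditions: toluene (degassed), 110 °C, Ar; work-up under Ar
Reagents that add atoms: none
Why: Heat breaks the bond between the carbinol carbon and the ring carbonyl in a conrotatory four-electron electrocyclic opening in which the hydroxyl donor rotates outward, so the pyranonyl group turns inward and the ketene carbon of 10 lies next to the pyranone C–H carbon, the future C8a. A disrotatory six-electron electrocyclisation across the ketene C=C, the enol C=C and the C4a=C8a bond of ring C then forms C8–C8a and closes the six-membered carbocycle ring A as dienone 11, and transfer of the C8a proton to the C8 oxygen aromatises it to 12. The closest known reaction type is the Moore rearrangement of 4-aryl-, 4-heteroaryl- and 4-alkenyl-4-hydroxycyclobutenones to hydroquinones. No stereocentre survives, since the carbinol centre of 9 becomes sp2 on opening and the C8a centre of 11 is lost on enolisation. The step needs torquoselectivity, secured by the outward preference of the hydroxyl group, and regioselective closure, secured because the only other neighbour of C4a in ring C is the C4 carbonyl carbon and because the enol O–H to C4=O hydrogen bond holds ring C with C8a facing the ketene. Exclusion of oxygen keeps 12 at the hydroquinone level, and the same hydrogen bond marks the C5 hydroxyl as the unreactive one in step 6.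

**Step 6**
Reactants: 12 5,8-dihydroxy-6,7-dimethoxy-2-(2,4,5-trimethoxyphenyl)-4H-chromen-4-one
Product: 13 agehoustin E, 5-hydroxy-6,7,8-trimethoxy-2-(2,4,5-trimethoxyphenyl)-4H-chromen-4-one
Conditions: MeI (1.05 equiv), K2CO3 (1.1 equiv), acetone (degassed), rt, Ar
Reagents that add atoms: iodomethane, CI
Why: This is a Williamson-type phenol O-methylation under chelation control, a standard selectivity of 5-hydroxyflavones, in which the C5 hydroxyl is tied to the C4 carbonyl by a hydrogen bond and resists K2CO3 and a single equivalent of MeI at room temperature, so only the C8 phenoxide reacts, while exclusion of air prevents oxidation to the quinone.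

**Compound list**
1 | 2,4,5-trimethoxybenzaldehyde | COc1cc(OC)c(C=O)cc1OC | starting material
2 | trans-1-methoxy-3-(trimethylsilyloxy)buta-1,3-diene | CO/C=C/C(=C)O[Si](C)(C)C | starting material
3 | rac-cis-6-methoxy-2-(2,4,5-trimethoxyphenyl)-4-(trimethylsilyloxy)-3,6-dihydro-2H-pyran | CO[C@@H]1C=C(O[Si](C)(C)C)C[C@H](c2cc(OC)c(OC)cc2OC)O1 | intermediate
4 | rac-2-(2,4,5-trimethoxyphenyl)-2,3-dihydro-4H-pyran-4-one | O=C1C=COC(c2cc(OC)c(OC)cc2OC)C1 | intermediate
5 | rac-5-iodo-2-(2,4,5-trimethoxyphenyl)-2,3-dihydro-4H-pyran-4-one | O=C1C(I)=COC(c2cc(OC)c(OC)cc2OC)C1 | intermediate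
6 | 5-iodo-2-(2,4,5-trimethoxyphenyl)-4H-pyran-4-one | O=c1cc(-c2cc(OC)c(OC)cc2OC)occ1I | intermediate
7 | dimethyl squarate | COC1=C(OC)C(=O)C1=O | starting material
8 | [4-oxo-6-(2,4,5-trimethoxyphenyl)-4H-pyran-3-yl]magnesium chloride (LiCl complex) | O=c1cc(-c2cc(OC)c(OC)cc2OC)occ1[Mg]Cl | intermediate
9 | rac-4-hydroxy-2,3-dimethoxy-4-[4-oxo-6-(2,4,5-trimethoxyphenyl)-4H-pyran-3-yl]cyclobut-2-en-1-one | COC1=C(OC)C(O)(c2coc(-c3cc(OC)c(OC)cc3OC)cc2=O)C1=O | intermediate
10 | (3Z)-4-hydroxy-2,3-dimethoxy-4-[4-oxo-6-(2,4,5-trimethoxyphenyl)-4H-pyran-3-yl]buta-1,3-dien-1-one (hydroxyl trans to the ketene arm) | O=C=C(OC)/C(OC)=C(/O)c1coc(-c2cc(OC)c(OC)cc2OC)cc1=O | intermediate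
11 | rac-5-hydroxy-6,7-dimethoxy-2-(2,4,5-trimethoxyphenyl)-8aH-chromene-4,8-dione | COC1=C(OC)C(=O)C2OC(c3cc(OC)c(OC)cc3OC)=CC(=O)C2=C1O | intermediate
12 | 5,8-dihydroxy-6,7-dimethoxy-2-(2,4,5-trimethoxyphenyl)-4H-chromen-4-one | COc1cc(OC)c(-c2cc(=O)c3c(O)c(OC)c(OC)c(O)c3o2)cc1OC | intermediate
13 | agehoustin E | COc1cc(OC)c(-c2cc(=O)c3c(O)c(OC)c(OC)c(OC)c3o2)cc1OC | target

Total step count: 6. Longest linear sequence: 6 steps (1 to 13).

**Steps most likely to fail**

First, step 4.
- What may go wrong: the magnesiated pyranone may fragment by anti beta-elimination, because its ring oxygen would leave as a stabilised diketone enolate. The exchange reagent may also attack the unsubstituted ring carbon next to oxygen. The chelated Grignard reagent may add too slowly to the squarate.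
- Fallback: it sets out from 5 and moves the construction of ring A to the dihydro level. There the ring oxygen could leave only as a plain alkoxide, as in the well-behaved 5-magnesiated 1,3-dioxin-4-ones.
- Exchange of 5 with iPrMgCl·LiCl at −40 °C would give [4-oxo-6-(2,4,5-trimethoxyphenyl)-5,6-dihydro-4H-pyran-3-yl]magnesium chloride F1.
- F1 adds to 7 to give 4-hydroxy-2,3-dimethoxy-4-[4-oxo-6-(2,4,5-trimethoxyphenyl)-5,6-dihydro-4H-pyran-3-yl]cyclobut-2-en-1-one F2.
- Heating F2 in degassed toluene forms the same C8–C8a bond, now on a C=C bond with no cyclic conjugation to lose. This gives 5,8-dihydroxy-6,7-dimethoxy-2-(2,4,5-trimethoxyphenyl)chroman-4-one F3.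
- MeI and K2CO3 then etherify the free C8 hydroxyl to 5-hydroxy-6,7,8-trimethoxy-2-(2,4,5-trimethoxyphenyl)chroman-4-one F4.
- The classical flavanone-to-flavone dehydrogenation (catalytic I2, DMSO, 120 °C) brings the sequence back to the route at 13.

Second, step 5.
- What may go wrong: the six-electron closure may be slow because it costs ring C its cyclic conjugation. That leaves time for a minor hydroxyl-inward opening with capture of the ketene by the hydroxyl group, for retro-addition of the tertiary carbinol, and for aerial oxidation of the free hydroquinone.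
- Fallback: it sets out from 9 and caps the carbinol oxygen. The unproductive channels are then closed, the reversible ring opening can be driven at higher temperature, and the two ring A oxygens are told apart by a protecting group instead of by chelation.
- TBSOTf and 2,6-lutidine in CH2Cl2 would give 4-(tert-butyldimethylsilyloxy)-2,3-dimethoxy-4-[4-oxo-6-(2,4,5-trimethoxyphenyl)-4H-pyran-3-yl]cyclobut-2-en-1-one F5.
- Heating F5 in p-xylene at 140 °C gives 5-(tert-butyldimethylsilyloxy)-8-hydroxy-6,7-dimethoxy-2-(2,4,5-trimethoxyphenyl)-4H-chromen-4-one F6.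
- MeI and K2CO3 in DMF give 5-(tert-butyldimethylsilyloxy)-6,7,8-trimethoxy-2-(2,4,5-trimethoxyphenyl)-4H-chromen-4-one F7.
- Bu4NF buffered with acetic acid in THF at 0 °C removes the silyl group, and the sequence rejoins the route at 13.

Third, step 3.
- What may go wrong: hydride abstraction may stall because the lone pair of the ring oxygen is engaged in the vinylogous ester. The electron-rich trimethoxyphenyl ring may be over-oxidised through charge-transfer chemistry. Iodine may be lost on prolonged heating.
- Fallback: it sets out from 5 and replaces hydride abstraction by enolate chemistry at low temperature.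
- LiN(SiMe3)2 in THF at −78 °C followed by PhSeCl would place selenium at C3 anti to the aryl group. This gives rac-trans-5-iodo-3-(phenylselanyl)-2-(2,4,5-trimethoxyphenyl)-2,3-dihydro-4H-pyran-4-one F8.
- H2O2 with pyridine in CH2Cl2 at 0 °C oxidises F8 to rac-trans-5-iodo-3-(phenylseleninyl)-2-(2,4,5-trimethoxyphenyl)-2,3-dihydro-4H-pyran-4-one F9.
- The selenoxide of F9 stands syn to the C2 hydrogen and undergoes syn-elimination below room temperature, which returns to the route at 6.

**Further compounds**
F1 | step 4 | rac-[4-oxo-6-(2,4,5-trimethoxyphenyl)-5,6-dihydro-4H-pyran-3-yl]magnesium chloride | O=C1CC(c2cc(OC)c(OC)cc2OC)OC=C1[Mg]Cl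
F2 | step 4 | 4-hydroxy-2,3-dimethoxy-4-[4-oxo-6-(2,4,5-trimethoxyphenyl)-5,6-dihydro-4H-pyran-3-yl]cyclobut-2-en-1-one (racemic, both diastereomers) | COC1=C(OC)C(O)(C2=COC(c3cc(OC)c(OC)cc3OC)CC2=O)C1=O
F3 | step 4 | rac-5,8-dihydroxy-6,7-dimethoxy-2-(2,4,5-trimethoxyphenyl)chroman-4-one | COc1cc(OC)c(C2CC(=O)c3c(O)c(OC)c(OC)c(O)c3O2)cc1OC
F4 | step 4 | rac-5-hydroxy-6,7,8-trimethoxy-2-(2,4,5-trimethoxyphenyl)chroman-4-one | COc1cc(OC)c(C2CC(=O)c3c(O)c(OC)c(OC)c(OC)c3O2)cc1OC
F5 | step 5 | rac-4-(tert-butyldimethylsilyloxy)-2,3-dimethoxy-4-[4-oxo-6-(2,4,5-trimethoxyphenyl)-4H-pyran-3-yl]cyclobut-2-en-1-one | COC1=C(OC)C(O[Si](C)(C)C(C)(C)C)(c2coc(-c3cc(OC)c(OC)cc3OC)cc2=O)C1=O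
F6 | step 5 | 5-(tert-butyldimethylsilyloxy)-8-hydroxy-6,7-dimethoxy-2-(2,4,5-trimethoxyphenyl)-4H-chromen-4-one | COc1cc(OC)c(-c2cc(=O)c3c(O[Si](C)(C)C(C)(C)C)c(OC)c(OC)c(O)c3o2)cc1OC
F7 | step 5 | 5-(tert-butyldimethylsilyloxy)-6,7,8-trimethoxy-2-(2,4,5-trimethoxyphenyl)-4H-chromen-4-one | COc1cc(OC)c(-c2cc(=O)c3c(O[Si](C)(C)C(C)(C)C)c(OC)c(OC)c(OC)c3o2)cc1OC
F8 | step 3 | rac-trans-5-iodo-3-(phenylselanyl)-2-(2,4,5-trimethoxyphenyl)-2,3-dihydro-4H-pyran-4-one | O=C1C(I)=CO[C@@H](c2cc(OC)c(OC)cc2OC)[C@@H]1[Se]c1ccccc1
F9 | step 3 | rac-trans-5-iodo-3-(phenylseleninyl)-2-(2,4,5-trimethoxyphenyl)-2,3-dihydro-4H-pyran-4-one | O=C1C(I)=CO[C@@H](c2cc(OC)c(OC)cc2OC)[C@@H]1[Se](=O)c1ccccc1
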